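In a one-step, first-order world a flask has a half-life that ignores the charge, much like a time constant. Sunday's run starts with a lag, so it is not that world, but the same clock can still be read from it.

| flask | starting material | catalyst | product | time |
|---|---|---|---|---|
| Sunday's | 0.500 M | 0.0400 M |  |  |
| Wednesday's | 0.300 M | 0.0400 M |  |  |
| Thursday's | 0.500 M | 0.0400 M | 0.150 M |  |
| Tuesday's | 0.500 M | 0.0800 M |  |  |
| Monday's | 0.170 M | 0.0200 M |  | 3.7 h |

| run | time / h | [product] / M |
|---|---|---|
| Sunday's run | 0.53 | 0.004 |
| Sunday's run | 1.1 | 0.030 |
| Sunday's run | 1.6 | 0.048 |
| Sunday's run | 2.1 | 0.123 |
| Sunday's run | 2.6 | 0.221 |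
| Sunday's run | 3.2 | 0.344 |
| Sunday's run | 3.7 | 0.429 |
| Wednesday's run | 0.53 | 0.001 |
| Wednesday's run | 1.1 | 0.021 |
| Wednesday's run | 1.6 | 0.042 |
| Wednesday's run | 2.1 | 0.087 |
| Wednesday's run | 2.6 | 0.123 |
| Wednesday's run | 3.2 | 0.175 |
| Wednesday's run | 3.7 | 0.232 |
| Thursday's run | 0.53 | 0.338 |
| Thursday's run | 1.1 | 0.499 |
| Thursday's run | 1.6 | 0.598 |
| Thursday's run | 2.1 | 0.640 |
| Thursday's run | 2.6 | 0.644 |
| Thursday's run | 3.2 | 0.654 |
| Thursday's run | 3.7 | 0.651 |
| Tuesday's run | 0.53 | 0.006 |
| Tuesday's run | 1.1 | 0.077 |
| Tuesday's run | 1.6 | 0.183 |
| Tuesday's run | 2.1 | 0.305 |
| Tuesday's run | 2.6 | 0.444 |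
| Tuesday's run | 3.2 | 0.506 |
| Tuesday's run | 3.7 | 0.494 |

(scatter of a reading: 0.005 M)

- Overall: starting material -> product, with catalyst as catalyst.
- Constant volume, constant temperature.
- A reading of a species includes what of it is bound.
- An order is taken over about fifteen percent of the charge, up and down.

* order of the initial rate in [starting material], near the charge of the Sunday's run, the rate being that where two percent of its starting material are product (one fixed amount of product, the same in the runs compared)
* order of the initial rate in [catalyst], near the charge of the Sunday's run, the rate being that where two percent of its starting material are product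
* the Wednesday's run starts with 0.200 M less of starting material than the Sunday's run, and with no product. Compared where both hold the same amount of starting material, once fifteen percent of what the Wednesday's run was charged with has turned into product, is the Wednesday's run faster, slower or alike (within a tenth)?
* product in the Monday's run at 3.7 h, as a share of the starting material charged

One side holds that product breeds product (autocatalysis). Thursday's run speaks for it: it has made 0.188 M of new product at 0.53 h, while Sunday's run holds 0.004 M at that time. That side is the forecast. Its ground is this: “Thursday's added product removes it, so product speeds the reaction”. It gives order 0.7 in starting material, order 0.7 in catalyst, Wednesday's run slower, and 20% for Monday's run.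

I hold to the clock. The half-time is the time at which the product made comes to half of the starting material charged. Interpolating between readings gives 2.74 h for Sunday's run and 2.91 h for Wednesday's. Wednesday's is longer, but by a factor of 1.06, while its charge is 0.600 of Sunday's.

Tuesday's run has twice Sunday's catalyst and a half-time of 1.87 h. So I define the stretch f, the factor by which the half-time grows when the catalyst is halved at Sunday's charge of starting material, as Sunday's half-time over Tuesday's: 1.46.

Monday's run has Sunday's catalyst halved, and its charge lies nearer Wednesday's than Sunday's. I therefore assume it runs on Wednesday's clock slowed by f. Its 3.7 h then corresponds to 2.53 h in Wednesday's run, where the readings interpolate to 39.3% of the charge. My figure is higher than the forecast's.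

The simulation gives order 0.30 in starting material, order 0.69 in catalyst, Wednesday's run slower, and 35.6% for Monday's run, which is 16 percentage points above the forecast and 3.7 points below my figure.

    active catalyst + starting material ⇌ catalyst-substrate complex, settled at all times (36.50 M⁻¹)
    catalyst-substrate complex + active catalyst → product + 2 active catalyst (132.8 M⁻¹ h⁻¹)
    catalyst → active catalyst (4.464 h⁻¹)
    starting material + product → 2 product (3.780 M⁻¹ h⁻¹)

Wednesday's readings pass 35.6% of their charge at 2.38 h, so on my assumption Monday's run took a stretch of 1.55, against the carried 1.46. The forecast's view has its region where product is charged: Thursday's half-time is 0.718 h, against Sunday's 2.74 h. The quarter-time is when product made reaches a quarter of the charge. Tuesday's quarter-time of 1.36 h times the stretch is 1.99 h, and Sunday's quarter-time is 2.13 h.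

The readings stem from a simulated flask on assumed constants, and the scatter is random.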